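## Structural features

The target carries two 7-methoxy-2H-chromen-2-one (coumarin) units on a 1,4-dimethylcyclohexene. Ring system B is bonded through C8' directly to ring carbon C6, and ring system A through C8 to an (E)-ethenyl bridge that ends on the quaternary carbon C1. C1 (methyl, alkenyl) and C6 (hydrogen, aryl) are adjacent stereocentres, both R, with the alkenyl arm and the aryl group on the same face. The ring alkene C4=C5 lies next to C6, so C6–H is allylic and benzylic at once. The fragile groups are the two lactones (hydroxide, alkoxide), the trisubstituted ring alkene (acid, electrophiles), the doubly activated C6–H, and the 1,5-diene formed by the C1 alkenyl group and C4=C5 (prolonged strong heating). The real difficulty is the C6–C8' bond: an arene carbon flanked by two oxygen-bearing carbons (C7' and C8a') must be attached to a secondary carbon next to a quaternary one, with control of relative and absolute configuration. The key step uses this pattern: C8' and C7' are taken as the two carbons of a silyloxyalkyne already bonded to C6, and C8a', C4a', C5' and C6' as a vinylketene, so the benzene ring of ring system B grows onto a slim C6–C(sp) bond. Ring system A is attached last, at the free end of a C1 vinyl group that has no allylic hydrogen on the C1 side.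

## Logic of the disconnections

33 ⇒ 29 + 32. The bond between C8 of ring system A and the terminal carbon of the C1 alkenyl arm is cut. This removes a complete coumarin and leaves a plain vinyl group. The forward Heck reaction must arylate the terminal carbon of a neopentyl-type alkene with a doubly ortho-substituted aryl iodide; the quaternary C1 guarantees that β-hydride elimination gives only the (E)-styrene.

32 ⇒ 31 ⇒ 30. The O–CH3 bond and then the C8–I bond are cut, leading back to a commercial hydroxycoumarin. The forward iodination must go to C8 and not to C6.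

29 ⇒ 27 ⇒ 24 + 25. The methyl ether at C7' is traced to the silyl ether that the key step delivers. The pyranone is then opened at C3'=C4' and at the lactone C2'–O1' bond. This reduces ring system B to a salicylaldehyde with its two oxygens already differentiated. The forward olefination–lactonisation needs the free hydroxyl ortho to the formyl group and must not disturb the silyl ether or the alkenes.

24 ⇒ 23. The formyl group is traced to a dimethyl acetal, because a free aldehyde on the ketene precursor would not survive diazo transfer and photolysis. The forward hydrolysis must be mild enough for the aryl silyl ether.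

23 ⇒ 14 + 19 (key disconnection). The bonds C8'–C8a', C7'–C6' and C8a'–C4a' are cut, which takes the whole benzene ring of ring system B apart into an alkyne and a four-carbon vinylketene precursor. The crowded aryl–C6 bond becomes an alkyne–C6 bond, and the stereochemical problem shrinks to a cyclohexene carrying a vinyl and an ethynyl group cis. The forward step demands regiocontrol in the ketene–alkyne addition and tolerance of the two spectator alkenes.

19 ⇒ 17 ⇒ 15 + 16. The C=N2 unit is traced to a methyl ketone, and the enone C3=C4 bond is cut between two commercial partners. The forward diazo transfer must act at the methyl group of an enone without diazomethane.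

14 ⇒ 11 ⇒ 10. The O–C(sp) bond of the ynol ether is cut to a terminal alkyne, and this to its C-silylated form. The labile ynol ether is thus made only immediately before use. The forward step has to oxidise a hindered lithium acetylide and silylate the ynolate at oxygen.

10 ⇒ 9. The C=CH2 bond of the C1 vinyl group is cut to an aldehyde. The forward methylenation meets a hindered aldehyde that cannot enolise.

9 ⇒ 7. The C1–CH3 bond is cut, which removes the quaternary centre. The forward alkylation must bring the methyl group in anti to the alkynyl group on C6.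

7 ⇒ 5 + 6. The C1–C6 and C2–C3 bonds are cut (Diels–Alder). The ring, the C4=C5 alkene and the C6 stereocentre come from a diene and a three-carbon enal. The forward step needs regiocontrol (reinforced by both diene substituents), endo selectivity and a chiral catalyst for the absolute configuration at C6.

5 ⇒ 3 + 4 and 3 ⇒ 1 + 2. The two C(sp2)–C(sp2) and C(sp)–C(sp2) bonds flanking the disubstituted alkene are cut. All four pieces are commercial, and the (E) geometry comes from 2 and must be retained in both couplings.

## Other disconnections considered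

Alternative 1: The cut is at C1–CH3 and C6–C(aryl), both made across a C1=C6 double bond. In the forward key step the dienyl boronate 4,4,5,5-tetramethyl-2-(4-methylcyclohexa-1,3-dien-1-yl)-1,3,2-dioxaborolane A2 is turned into an ate complex with methyllithium. An arylpalladium species from 2,6-dimethoxyphenyl trifluoromethanesulfonate A3 (Pd(OAc)2, MandyPhos) then attacks C6 and triggers a 1,2-shift of methyl from boron to C1. The product is the tertiary boronate A1 with boron and aryl cis.
- In favour: one catalytic step would set both stereocentres, the anti relationship of methyl and aryl follows from the mechanism, and the C–B bond could become the alkenyl arm by a Zweifel-type olefination.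
- Against: the alkene that must accept the aryl group is part of a conjugated diene, so an allylpalladium pathway and 1,4-addition can compete. Methyl is a reluctant migrating group. The electrophile is doubly ortho-substituted. The crowded aryl–C6 bond is made by coupling at the most hindered position.
- Structure: ring B arrives as a symmetrical dimethoxyarene that still needs mono-demethylation, ortho-formylation and lactonisation next to acid-sensitive alkenes, whereas 23 arrives with hydroxyl, protected oxygen and the formyl carbon already differentiated.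
- Mechanism: stereocontrol by a stereospecific addition is better than the conformational control relied on in step 4 of the chosen plan.
- Step economy: up to the cyclohexene core it is the equal or the better; over the whole route the arene end game should cancel that advantage.

Alternative 2: The cut is at C4=C5. In the forward key step the acyclic diene A5 is closed by the second-generation Grubbs catalyst between the C6 vinyl group and the isopropenyl end of the C1 side chain, giving the silyl ether A4.
- In favour: closure of a trisubstituted cyclohexene by metathesis is highly dependable. As a ring-forming event it is more predictable than either the cycloaddition of step 3 or the benzannulation of step 10, and on this point it is the better plan. The key step carries no stereochemical risk.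
- Against: both stereocentres, a quaternary carbon next to a tertiary one bearing a doubly ortho-substituted aryl group, must be set in an open chain beforehand. The C1 arm has to stay oxygenated during metathesis, because a C1 vinyl group would close a cyclopentene with the isopropenyl group, so three further steps are needed to reach the vinyl group. Ring B needs the same arene end game as in alternative 1.
- Structure: the ring is made last and the stereocentres first, the reverse of the chosen plan.
- Mechanism: it is the equal or the better, since no selectivity is asked of the key step.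
- Step economy: it should be clearly longer.

Alternative 3: The cut is at C5–C6. In the forward key step BF3·OEt2 ionises the benzylic alcohol of the acyclic nitrile A7, and the (Z)-vinylsilane attacks the cation through its silicon-bearing carbon. Loss of the silyl group gives the cyclohexene nitrile A6 with aryl and nitrile cis.
- In favour: two ortho methoxy groups make ionisation easy, silicon fixes the position of the ring alkene, and ring and C6 stereocentre form in one step. No photochemistry or diazo compound is needed, so it is operationally simpler, and on this point it is the better plan. The nitrile is a compact precursor of the C1 alkenyl arm.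
- Against: the relative configuration rests on discrimination between methyl and nitrile at C1 in a cationic transition state. The product A6, with an electron-rich aryl group on an allylic carbon, could re-ionise under the Lewis acid. The (Z)-vinylsilane and an enantioenriched cyano-substituted quaternary centre must be secured first. Ring B again needs demethylation, formylation and lactonisation.
- Structure: the aryl–C6 bond is present from a simple carbonyl addition, which avoids an aryl coupling as neatly as the chosen plan does (equal).
- Mechanism: the diastereocontrol should be comparable to that of step 4 (equal).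
- Step economy: the way to the cyclohexene is of similar length, but the way from it to the target should be longer than from 23.

Key step: step 10

Remark on the structures: the ring alkene lies between C4 and C5, next to C6. A name of the type "6-substituted 1,4-dimethylcyclohex-3-ene" would put it at C3=C4, away from C6, and does not fit the connectivity. The systematic names below therefore use lowest-locant numbering (the alkynyl- or aryl-bearing carbon is C2 of a cyclohex-3-ene, or C1 of a cyclohex-2-en-1-yl group), while C1–C6 in the discussion keep the meaning used above.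

Remark on descriptors: the descriptor of the alkynyl-bearing carbon changes from R to S in 11 and 12 only because substituent priorities change; no step inverts that centre.

Assumption: the (5S)-imidazolidinone catalyst is taken to expose the face of the acrolein iminium ion that leads to the 1R aldehyde, so the (5R)-catalyst is chosen for 7; if the sense proved opposite, the other enantiomer of the catalyst would be used.

## Route

Step 1
Reactants: 1 ethynyltri(propan-2-yl)silane; 2 (E)-1,2-dichloroethene
Product: 3 [(3E)-4-chlorobut-3-en-1-yn-1-yl]tri(propan-2-yl)silane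
Conditions: Pd(PPh3)4 (cat.), CuI (cat.), n-BuNH2, 2 (5 equiv), Et2O, rt
Reagents that add atoms: none
Why: Sonogashira coupling of the terminal alkyne with one carbon–chlorine bond of the dichloroalkene; the excess of 2 suppresses double coupling and the alkene geometry is retained.

Step 2
Reactants: 3 [(3E)-4-chlorobut-3-en-1-yn-1-yl]tri(propan-2-yl)silane; 4 4,4,5,5-tetramethyl-2-(prop-1-en-2-yl)-1,3,2-dioxaborolane
Product: 5 [(3E)-5-methylhexa-3,5-dien-1-yn-1-yl]tri(propan-2-yl)silane
Conditions: Pd(OAc)2 (cat.), SPhos, K3PO4, THF/H2O, 50 °C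
Reagents that add atoms: none
Why: Suzuki–Miyaura coupling of an alkenyl chloride activated by the conjugated alkyne; the coupling is stereoretentive, so the (E)-diene should result.

Step 3
Reactants: 5 [(3E)-5-methylhexa-3,5-dien-1-yn-1-yl]tri(propan-2-yl)silane; 6 prop-2-enal
Product: 7 (1S,2R)-4-methyl-2-{[tri(propan-2-yl)silyl]ethynyl}cyclohex-3-ene-1-carbaldehyde (formyl and alkynyl cis)
Conditions: (5R)-5-benzyl-2,2,3-trimethylimidazolidin-4-one hydrochloride (20 mol%), 6 (4 equiv), MeCN/H2O 95:5, 0 °C → rt; minor trans (exo) adduct removed on SiO2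
Reagents that add atoms: none
Why: Iminium-ion-catalysed Diels–Alder reaction in which the terminal alkynyl group and the internal methyl group of the diene both direct the substituted diene terminus to the α-carbon of the enal. The endo transition state places formyl and alkynyl cis, and the benzyl group of the catalyst shields one face of the iminium ion, which sets C6. The exo adduct has the opposite configuration at the alkynyl-bearing carbon and must be removed before step 4, where C1 is erased.

Step 4
Reactants: 7 (1S,2R)-4-methyl-2-{[tri(propan-2-yl)silyl]ethynyl}cyclohex-3-ene-1-carbaldehyde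
Product: 9 (1S,2R)-1,4-dimethyl-2-{[tri(propan-2-yl)silyl]ethynyl}cyclohex-3-ene-1-carbaldehyde (formyl and alkynyl cis), via potassium enolate 8 (not isolated)
Conditions: KOtBu (1.2 equiv), MeI (3 equiv), THF, −40 → 0 °C
Reagents that add atoms: iodomethane, IC
Why: C-Methylation of the potassium enolate of an α-branched aldehyde. Allylic 1,3-strain with the exocyclic enolate turns the alkynyl group on C6 pseudoaxial, so iodomethane should approach C1 from the opposite face; the methyl group ends trans to the alkyne and the formyl group cis, which sets the quaternary centre C1.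

Step 5
Reactants: 9 (1S,2R)-1,4-dimethyl-2-{[tri(propan-2-yl)silyl]ethynyl}cyclohex-3-ene-1-carbaldehyde
Product: 10 {[(1R,6R)-6-ethenyl-3,6-dimethylcyclohex-2-en-1-yl]ethynyl}tri(propan-2-yl)silane (vinyl and alkynyl cis)
Conditions: Ph3PCH3Br, KOtBu, THF, 0 °C → rt
Reagents that add atoms: methyltriphenylphosphonium bromide, C[P+](c1ccccc1)(c1ccccc1)c1ccccc1.[Br-]
Why: Wittig methylenation of a hindered aldehyde that has no α-hydrogen, so C1 cannot epimerise.

Step 6
Reactants: 10 {[(1R,6R)-6-ethenyl-3,6-dimethylcyclohex-2-en-1-yl]ethynyl}tri(propan-2-yl)silane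
Product: 11 (3S,4R)-4-ethenyl-3-ethynyl-1,4-dimethylcyclohex-1-ene (vinyl and ethynyl cis)
Conditions: Bu4NF, THF, 0 °C → rt; pentane extraction, careful concentration
Reagents that add atoms: none
Why: Fluoride-induced cleavage of the C(sp)–Si bond; no other fluoride-sensitive group is present and the hydrocarbon product is handled cold because it is volatile.

Step 7
Reactants: 11 (3S,4R)-4-ethenyl-3-ethynyl-1,4-dimethylcyclohex-1-ene
Product: 14 ({[(1R,6R)-6-ethenyl-3,6-dimethylcyclohex-2-en-1-yl]ethynyl}oxy)tri(propan-2-yl)silane, via lithium acetylide 12 (not isolated), via lithium ynolate 13 (not isolated)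
Conditions: LiHMDS, THF, −78 → 0 °C; LiOOtBu (from t-BuOOH in decane + LiHMDS, THF, −78 °C), −78 → 0 °C; iPr3SiOTf, −78 °C → rt
Reagents that add atoms: tert-butyl hydroperoxide, CC(C)(C)OO; tri(propan-2-yl)silyl trifluoromethanesulfonate, CC(C)[Si](OS(=O)(=O)C(F)(F)F)(C(C)C)C(C)C
Why: Oxygen transfer from lithium tert-butyl peroxide to the lithium acetylide gives the lithium ynolate, and the bulky silyl triflate should react at oxygen and not at carbon to give the silyl ynol ether. Neither alkene reacts with the nucleophilic peroxide and the stereocentres are not touched.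

Step 8
Reactants: 15 2,2-dimethoxyacetaldehyde; 16 1-(triphenyl-λ5-phosphanylidene)propan-2-one
Product: 17 (3E)-5,5-dimethoxypent-3-en-2-one
Conditions: 15 (commercial aqueous solution), CH2Cl2, rt
Reagents that add atoms: none
Why: Wittig olefination with a stabilised acyl ylide, which tolerates water and should give the (E)-enone.

Step 9
Reactants: 17 (3E)-5,5-dimethoxypent-3-en-2-one
Product: 19 (3E)-1-diazo-5,5-dimethoxypent-3-en-2-one, via trifluoroacetyl diketone 18 (not isolated)
Conditions: LiHMDS, THF, −78 °C; CF3CO2CH2CF3; then 4-acetamidobenzenesulfonyl azide, Et3N, H2O (1 equiv), MeCN, rt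
Reagents that add atoms: 4-acetamidobenzenesulfonyl azide, CC(=O)Nc1ccc(cc1)S(=O)(=O)N=[N+]=[N-]
Why: Detrifluoroacetylative diazo transfer: the kinetic methyl enolate is trifluoroacetylated, the activated 1,3-diketone accepts the diazo group and the trifluoroacetyl group leaves on the sulfonamide. The method is made for α'-diazo enones and avoids diazomethane and an acid chloride next to the acetal.

Step 10
Reactants: 14 ({[(1R,6R)-6-ethenyl-3,6-dimethylcyclohex-2-en-1-yl]ethynyl}oxy)tri(propan-2-yl)silane; 19 (3E)-1-diazo-5,5-dimethoxypent-3-en-2-one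
Product: 23 6-(dimethoxymethyl)-2-[(1R,6R)-6-ethenyl-3,6-dimethylcyclohex-2-en-1-yl]-3-{[tri(propan-2-yl)silyl]oxy}phenol, via vinylketene 20 (not isolated), via vinylcyclobutenone 21 (not isolated), via dienylketene 22 (not isolated)
Conditions: 19 (1.3 equiv, in portions), hν (254 nm, quartz), degassed ClCH2CH2Cl, rt; then 80 °C
Reagents that add atoms: none
Why: Irradiation of 19 expels dinitrogen and the alkenyl group migrates (Wolff rearrangement) to give vinylketene 20. The electron-rich alkyne carbon of 14 that is bonded to C6 attacks the ketene carbonyl carbon and the oxygen-bearing alkyne carbon closes onto the ketene α-carbon in a [2+2] cycloaddition, giving 21 with the bonds C8'–C8a' and C7'–C6' in place. On warming, 21 opens reversibly in a four-electron electrocyclic step, and the rotamer with the alkenyl group turned inward is dienylketene 22. The benzene ring then closes by a thermal six-electron disrotatory electrocyclisation between the ketene carbon and the terminal alkene carbon (bond C8a'–C4a'), and tautomerisation gives phenol 23. The closest known reaction type is the Danheiser benzannulation of silyloxyalkynes with α-diazo enones under photochemical Wolff conditions. No stereocentre is formed, and C1 and C6 should pass unchanged because the conditions are neutral and neither centre carries an acidic hydrogen or a leaving group. The selectivity needed is regiochemical and is secured by the polarisation of the ynol ether, nucleophilic at the carbon remote from oxygen, which places the free hydroxyl and the silyl ether on either side of C8' and the acetal ortho to the hydroxyl. The isolated vinyl and ring alkenes are far poorer ketenophiles than the silyloxyalkyne and should stay untouched.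

Step 11
Reactants: 23 6-(dimethoxymethyl)-2-[(1R,6R)-6-ethenyl-3,6-dimethylcyclohex-2-en-1-yl]-3-{[tri(propan-2-yl)silyl]oxy}phenol
Product: 24 3-[(1R,6R)-6-ethenyl-3,6-dimethylcyclohex-2-en-1-yl]-2-hydroxy-4-{[tri(propan-2-yl)silyl]oxy}benzaldehyde
Conditions: pyridinium p-toluenesulfonate (cat.), acetone/H2O, rt
Reagents that add atoms: water, O
Why: Acid-catalysed hydrolysis of an electron-rich benzaldehyde dimethyl acetal, which is fast under conditions that leave the aryl silyl ether and the trisubstituted alkene alone.

Step 12
Reactants: 24 3-[(1R,6R)-6-ethenyl-3,6-dimethylcyclohex-2-en-1-yl]-2-hydroxy-4-{[tri(propan-2-yl)silyl]oxy}benzaldehyde; 25 ethyl 2-(triphenyl-λ5-phosphanylidene)acetate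
Product: 27 8-[(1R,6R)-6-ethenyl-3,6-dimethylcyclohex-2-en-1-yl]-7-{[tri(propan-2-yl)silyl]oxy}-2H-chromen-2-one, via hydroxycinnamate ester 26 (not isolated)
Conditions: 25 (1.5 equiv), PhNEt2, reflux
Reagents that add atoms: none
Why: Wittig olefination of the salicylaldehyde gives the o-hydroxycinnamate; at this temperature the alkene geometry equilibrates and the Z isomer lactonises with loss of ethanol. This is the classical coumarin synthesis from 3-substituted 2-hydroxy-4-alkoxybenzaldehydes.

Step 13
Reactants: 27 8-[(1R,6R)-6-ethenyl-3,6-dimethylcyclohex-2-en-1-yl]-7-{[tri(propan-2-yl)silyl]oxy}-2H-chromen-2-one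
Product: 29 8-[(1R,6R)-6-ethenyl-3,6-dimethylcyclohex-2-en-1-yl]-7-methoxy-2H-chromen-2-one, via 7-hydroxycoumarin 28 (not isolated)
Conditions: CsF (3 equiv), MeI (5 equiv), DMF, rt
Reagents that add atoms: iodomethane, IC
Why: Fluoride cleaves the aryl silyl ether and the caesium phenoxide is methylated in the same flask (Williamson ether synthesis). The lactone is not exposed to hydroxide or alkoxide.

Step 14
Reactants: 30 7-hydroxy-2H-chromen-2-one
Product: 31 7-hydroxy-8-iodo-2H-chromen-2-one
Conditions: iodine, KI, aqueous NH3, rt; then dilute H2SO4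
Reagents that add atoms: iodine, [I][I]
Why: Electrophilic aromatic iodination of the phenoxide, which under ammoniacal conditions should go to C8, the position ortho to the oxygen and next to the ring-fusion carbon.

Step 15
Reactants: 31 7-hydroxy-8-iodo-2H-chromen-2-one
Product: 32 8-iodo-7-methoxy-2H-chromen-2-one
Conditions: MeI, K2CO3, acetone, reflux
Reagents that add atoms: iodomethane, IC
Why: Williamson O-methylation of the phenol under conditions that leave the lactone intact.

Step 16
Reactants: 29 8-[(1R,6R)-6-ethenyl-3,6-dimethylcyclohex-2-en-1-yl]-7-methoxy-2H-chromen-2-one; 32 8-iodo-7-methoxy-2H-chromen-2-one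
Product: 33 7-methoxy-8-[(E)-2-[(1R,2R)-2-(7-methoxy-2-oxo-2H-chromen-8-yl)-1,4-dimethylcyclohex-3-en-1-yl]ethenyl]-2H-chromen-2-one
Conditions: Pd(OAc)2 (10 mol%), n-Bu4NCl, NaHCO3, 32 (1.5 equiv), DMF, 90 °C
Reagents that add atoms: none
Why: Heck reaction: zerovalent palladium inserts into the carbon–iodine bond and the aryl group is delivered to the terminal carbon of the vinyl group. Because C1 is quaternary, β-hydride elimination can only use the benzylic hydrogens and should give the (E)-alkene. The weak base spares both lactones and the stereocentres are not involved.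

## Compound list

1 | ethynyltri(propan-2-yl)silane | C#C[Si](C(C)C)(C(C)C)C(C)C | starting material
2 | (E)-1,2-dichloroethene | Cl/C=C/Cl | starting material
3 | [(3E)-4-chlorobut-3-en-1-yn-1-yl]tri(propan-2-yl)silane | Cl/C=C/C#C[Si](C(C)C)(C(C)C)C(C)C | intermediate
4 | 4,4,5,5-tetramethyl-2-(prop-1-en-2-yl)-1,3,2-dioxaborolane | CC(=C)B1OC(C)(C)C(C)(C)O1 | starting material
5 | [(3E)-5-methylhexa-3,5-dien-1-yn-1-yl]tri(propan-2-yl)silane | CC(=C)/C=C/C#C[Si](C(C)C)(C(C)C)C(C)C | intermediate
6 | prop-2-enal | C=CC=O | starting material
7 | (1S,2R)-4-methyl-2-{[tri(propan-2-yl)silyl]ethynyl}cyclohex-3-ene-1-carbaldehyde | O=C[C@H]1CCC(C)=C[C@H]1C#C[Si](C(C)C)(C(C)C)C(C)C | intermediate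
8 | potassium [(2R)-4-methyl-2-{[tri(propan-2-yl)silyl]ethynyl}cyclohex-3-en-1-ylidene]methanolate | [K+].[O-]C=C1CCC(C)=C[C@H]1C#C[Si](C(C)C)(C(C)C)C(C)C | intermediate
9 | (1S,2R)-1,4-dimethyl-2-{[tri(propan-2-yl)silyl]ethynyl}cyclohex-3-ene-1-carbaldehyde | O=C[C@@]1(C)CCC(C)=C[C@H]1C#C[Si](C(C)C)(C(C)C)C(C)C | intermediate
10 | {[(1R,6R)-6-ethenyl-3,6-dimethylcyclohex-2-en-1-yl]ethynyl}tri(propan-2-yl)silane | C=C[C@@]1(C)CCC(C)=C[C@H]1C#C[Si](C(C)C)(C(C)C)C(C)C | intermediate
11 | (3S,4R)-4-ethenyl-3-ethynyl-1,4-dimethylcyclohex-1-ene | C=C[C@@]1(C)CCC(C)=C[C@H]1C#C | intermediate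
12 | lithium 2-[(1S,6R)-6-ethenyl-3,6-dimethylcyclohex-2-en-1-yl]ethyn-1-ide | C=C[C@@]1(C)CCC(C)=C[C@H]1C#[C-].[Li+] | intermediate
13 | lithium 2-[(1R,6R)-6-ethenyl-3,6-dimethylcyclohex-2-en-1-yl]ethyn-1-olate | C=C[C@@]1(C)CCC(C)=C[C@H]1C#C[O-].[Li+] | intermediate
14 | ({[(1R,6R)-6-ethenyl-3,6-dimethylcyclohex-2-en-1-yl]ethynyl}oxy)tri(propan-2-yl)silane | C=C[C@@]1(C)CCC(C)=C[C@H]1C#CO[Si](C(C)C)(C(C)C)C(C)C | intermediate
15 | 2,2-dimethoxyacetaldehyde | COC(OC)C=O | starting material
16 | 1-(triphenyl-λ5-phosphanylidene)propan-2-one | CC(=O)C=P(c1ccccc1)(c1ccccc1)c1ccccc1 | starting material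
17 | (3E)-5,5-dimethoxypent-3-en-2-one | COC(OC)/C=C/C(C)=O | intermediate
18 | (5E)-1,1,1-trifluoro-7,7-dimethoxyhept-5-ene-2,4-dione | COC(OC)/C=C/C(=O)CC(=O)C(F)(F)F | intermediate
19 | (3E)-1-diazo-5,5-dimethoxypent-3-en-2-one | [N-]=[N+]=CC(=O)/C=C/C(OC)OC | intermediate
20 | (3E)-5,5-dimethoxypenta-1,3-dien-1-one | O=C=C/C=C/C(OC)OC | intermediate
21 | 4-[(1E)-3,3-dimethoxyprop-1-en-1-yl]-2-[(1R,6R)-6-ethenyl-3,6-dimethylcyclohex-2-en-1-yl]-3-{[tri(propan-2-yl)silyl]oxy}cyclobut-2-en-1-one (either configuration at C4 of the four-membered ring) | C=C[C@@]1(C)CCC(C)=C[C@H]1C1=C(O[Si](C(C)C)(C(C)C)C(C)C)C(/C=C/C(OC)OC)C1=O | intermediate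
22 | (3E,5E)-2-[(1R,6R)-6-ethenyl-3,6-dimethylcyclohex-2-en-1-yl]-7,7-dimethoxy-3-{[tri(propan-2-yl)silyl]oxy}hepta-1,3,5-trien-1-one | C=C[C@@]1(C)CCC(C)=C[C@H]1C(=C=O)/C(O[Si](C(C)C)(C(C)C)C(C)C)=C\C=C\C(OC)OC | intermediate
23 | 6-(dimethoxymethyl)-2-[(1R,6R)-6-ethenyl-3,6-dimethylcyclohex-2-en-1-yl]-3-{[tri(propan-2-yl)silyl]oxy}phenol | C=C[C@@]1(C)CCC(C)=C[C@H]1c1c(O[Si](C(C)C)(C(C)C)C(C)C)ccc(C(OC)OC)c1O | intermediate
24 | 3-[(1R,6R)-6-ethenyl-3,6-dimethylcyclohex-2-en-1-yl]-2-hydroxy-4-{[tri(propan-2-yl)silyl]oxy}benzaldehyde | C=C[C@@]1(C)CCC(C)=C[C@H]1c1c(O[Si](C(C)C)(C(C)C)C(C)C)ccc(C=O)c1O | intermediate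
25 | ethyl 2-(triphenyl-λ5-phosphanylidene)acetate | CCOC(=O)C=P(c1ccccc1)(c1ccccc1)c1ccccc1 | starting material
26 | ethyl (2E)-3-{3-[(1R,6R)-6-ethenyl-3,6-dimethylcyclohex-2-en-1-yl]-2-hydroxy-4-{[tri(propan-2-yl)silyl]oxy}phenyl}prop-2-enoate | C=C[C@@]1(C)CCC(C)=C[C@H]1c1c(O[Si](C(C)C)(C(C)C)C(C)C)ccc(/C=C/C(=O)OCC)c1O | intermediate
27 | 8-[(1R,6R)-6-ethenyl-3,6-dimethylcyclohex-2-en-1-yl]-7-{[tri(propan-2-yl)silyl]oxy}-2H-chromen-2-one | C=C[C@@]1(C)CCC(C)=C[C@H]1c1c(O[Si](C(C)C)(C(C)C)C(C)C)ccc2ccc(=O)oc12 | intermediate
28 | 8-[(1R,6R)-6-ethenyl-3,6-dimethylcyclohex-2-en-1-yl]-7-hydroxy-2H-chromen-2-one (present as its caesium salt) | C=C[C@@]1(C)CCC(C)=C[C@H]1c1c(O)ccc2ccc(=O)oc12 | intermediate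
29 | 8-[(1R,6R)-6-ethenyl-3,6-dimethylcyclohex-2-en-1-yl]-7-methoxy-2H-chromen-2-one | C=C[C@@]1(C)CCC(C)=C[C@H]1c1c(OC)ccc2ccc(=O)oc12 | intermediate
30 | 7-hydroxy-2H-chromen-2-one | Oc1ccc2ccc(=O)oc2c1 | starting material
31 | 7-hydroxy-8-iodo-2H-chromen-2-one | Oc1ccc2ccc(=O)oc2c1I | intermediate
32 | 8-iodo-7-methoxy-2H-chromen-2-one | COc1ccc2ccc(=O)oc2c1I | intermediate
33 | 7-methoxy-8-[(E)-2-[(1R,2R)-2-(7-methoxy-2-oxo-2H-chromen-8-yl)-1,4-dimethylcyclohex-3-en-1-yl]ethenyl]-2H-chromen-2-one | COc1ccc2ccc(=O)oc2c1/C=C/[C@@]1(C)CCC(C)=C[C@H]1c1c(OC)ccc2ccc(=O)oc12 | target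

## Step count and weak points

Total: 16 steps. Longest linear sequence: 12 steps (steps 1–7, 10–13 and 16); steps 8–9 and 14–15 are side branches.

Step 10 (key step). The cycloaddition of the vinylketene to an alkyne whose substituent is secondary and stands next to a quaternary carbon may be slower than loss of the ketene by dimerisation or decay, so that the ynol ether is recovered or slowly hydrolysed. The fallback sets out from 14 and changes the ketene source and the origin of the formyl carbon. But-2-enoyl chloride would be added slowly, in large excess, with Et3N to 14 in toluene at 80–110 °C. The parent vinylketene is then generated thermally by 1,4-dehydrochlorination and should pass through the same cycloaddition and electrocyclic cascade to 2-[(1R,6R)-6-ethenyl-3,6-dimethylcyclohex-2-en-1-yl]-3-{[tri(propan-2-yl)silyl]oxy}phenol F1. Magnesium-mediated ortho-formylation (MgCl2, Et3N, paraformaldehyde, MeCN, reflux) at the only free position ortho to the hydroxyl would then come back to the route at 24.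

Step 3. The alkynyl-substituted diene may be too unreactive toward the iminium ion, and endo selectivity or enantioselectivity may erode; the exo adduct carries the wrong configuration at C6. The fallback sets out from 5 and uses a covalently bound auxiliary and a chelating Lewis acid instead of an amine catalyst. (4R)-4-Benzyl-1,3-oxazolidin-2-one would be acylated (n-BuLi, acryloyl chloride) to (4R)-3-acryloyl-4-benzyl-1,3-oxazolidin-2-one F2. Cycloaddition with 5 (Et2AlCl, CH2Cl2, −78 → −30 °C) should give the endo imide (4R)-4-benzyl-3-[(1S,2R)-4-methyl-2-{[tri(propan-2-yl)silyl]ethynyl}cyclohex-3-ene-1-carbonyl]-1,3-oxazolidin-2-one F3, which could be purified by crystallisation. Reduction with LiBH4 would release the auxiliary and give [(1S,2R)-4-methyl-2-{[tri(propan-2-yl)silyl]ethynyl}cyclohex-3-en-1-yl]methanol F4, and Swern oxidation would come back at 7.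

Step 4. Facial discrimination by the slim alkynyl group may be poor, and O-methylation or aldol condensation of the aldehyde enolate may compete. The fallback sets out from 7 and moves the alkylation to an ester enolate, where allylic strain is larger and O-alkylation is not an issue. Pinnick oxidation would give (1S,2R)-4-methyl-2-{[tri(propan-2-yl)silyl]ethynyl}cyclohex-3-ene-1-carboxylic acid F5, and MeI/K2CO3 in DMF its methyl ester, methyl (1S,2R)-4-methyl-2-{[tri(propan-2-yl)silyl]ethynyl}cyclohex-3-ene-1-carboxylate F6. Treatment with LDA then MeI should give methyl (1S,2R)-1,4-dimethyl-2-{[tri(propan-2-yl)silyl]ethynyl}cyclohex-3-ene-1-carboxylate F7. LiAlH4 would give [(1S,2R)-1,4-dimethyl-2-{[tri(propan-2-yl)silyl]ethynyl}cyclohex-3-en-1-yl]methanol F8, and Swern oxidation would come back at 9.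

Step 16. Carbopalladation of a neopentyl-type alkene by a doubly ortho-substituted arylpalladium species may be slow, so that reduction or homocoupling of the aryl iodide, or arylation of a coumarin C3=C4 bond, takes over. The fallback sets out from 29 and replaces carbopalladation by metathesis and transmetalation. Cross-metathesis of 29 with 2-ethenyl-4,4,5,5-tetramethyl-1,3,2-dioxaborolane (second-generation Grubbs catalyst, toluene, 60 °C; the ring alkene and the coumarin alkenes are inert) should give 8-[(1R,6R)-3,6-dimethyl-6-[(E)-2-(4,4,5,5-tetramethyl-1,3,2-dioxaborolan-2-yl)ethenyl]cyclohex-2-en-1-yl]-7-methoxy-2H-chromen-2-one F9. Suzuki coupling with 32 (Pd(dppf)Cl2, K3PO4, dioxane/H2O, 60 °C) would come back at 33.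

Step 12. Prolonged heating above 200 °C may trigger sigmatropic rearrangement of the 1,5-diene unit or migration of the silyl group. The fallback sets out from 24 and replaces thermal equilibration by a kinetically Z-selective olefination at low temperature. Ethyl 2-[bis(2-methylphenoxy)phosphoryl]acetate and NaH (2.1 equiv) in THF at −78 → 0 °C should give ethyl (2Z)-3-{3-[(1R,6R)-6-ethenyl-3,6-dimethylcyclohex-2-en-1-yl]-2-hydroxy-4-{[tri(propan-2-yl)silyl]oxy}phenyl}prop-2-enoate F10 as its phenoxide, which should lactonise at or below room temperature and come back at 27.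

## Further compounds

F1 | step 10 | 2-[(1R,6R)-6-ethenyl-3,6-dimethylcyclohex-2-en-1-yl]-3-{[tri(propan-2-yl)silyl]oxy}phenol | C=C[C@@]1(C)CCC(C)=C[C@H]1c1c(O[Si](C(C)C)(C(C)C)C(C)C)cccc1O
F2 | step 3 | (4R)-3-acryloyl-4-benzyl-1,3-oxazolidin-2-one | C=CC(=O)N1[C@H](Cc2ccccc2)COC1=O
F3 | step 3 | (4R)-4-benzyl-3-[(1S,2R)-4-methyl-2-{[tri(propan-2-yl)silyl]ethynyl}cyclohex-3-ene-1-carbonyl]-1,3-oxazolidin-2-one | O=C([C@H]1CCC(C)=C[C@H]1C#C[Si](C(C)C)(C(C)C)C(C)C)N1[C@H](Cc2ccccc2)COC1=O
F4 | step 3 | [(1S,2R)-4-methyl-2-{[tri(propan-2-yl)silyl]ethynyl}cyclohex-3-en-1-yl]methanol | OC[C@H]1CCC(C)=C[C@H]1C#C[Si](C(C)C)(C(C)C)C(C)C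
F5 | step 4 | (1S,2R)-4-methyl-2-{[tri(propan-2-yl)silyl]ethynyl}cyclohex-3-ene-1-carboxylic acid | OC(=O)[C@H]1CCC(C)=C[C@H]1C#C[Si](C(C)C)(C(C)C)C(C)C
F6 | step 4 | methyl (1S,2R)-4-methyl-2-{[tri(propan-2-yl)silyl]ethynyl}cyclohex-3-ene-1-carboxylate | COC(=O)[C@H]1CCC(C)=C[C@H]1C#C[Si](C(C)C)(C(C)C)C(C)C
F7 | step 4 | methyl (1S,2R)-1,4-dimethyl-2-{[tri(propan-2-yl)silyl]ethynyl}cyclohex-3-ene-1-carboxylate | COC(=O)[C@@]1(C)CCC(C)=C[C@H]1C#C[Si](C(C)C)(C(C)C)C(C)C
F8 | step 4 | [(1S,2R)-1,4-dimethyl-2-{[tri(propan-2-yl)silyl]ethynyl}cyclohex-3-en-1-yl]methanol | OC[C@@]1(C)CCC(C)=C[C@H]1C#C[Si](C(C)C)(C(C)C)C(C)C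
F9 | step 16 | 8-[(1R,6R)-3,6-dimethyl-6-[(E)-2-(4,4,5,5-tetramethyl-1,3,2-dioxaborolan-2-yl)ethenyl]cyclohex-2-en-1-yl]-7-methoxy-2H-chromen-2-one | CC1(C)OB(/C=C/[C@@]2(C)CCC(C)=C[C@H]2c2c(OC)ccc3ccc(=O)oc23)OC1(C)C
F10 | step 12 | ethyl (2Z)-3-{3-[(1R,6R)-6-ethenyl-3,6-dimethylcyclohex-2-en-1-yl]-2-hydroxy-4-{[tri(propan-2-yl)silyl]oxy}phenyl}prop-2-enoate | C=C[C@@]1(C)CCC(C)=C[C@H]1c1c(O[Si](C(C)C)(C(C)C)C(C)C)ccc(/C=C\C(=O)OCC)c1O
A1 | alternative 1 | 2-[(1R,2R)-2-(2,6-dimethoxyphenyl)-1,4-dimethylcyclohex-3-en-1-yl]-4,4,5,5-tetramethyl-1,3,2-dioxaborolane | CC1(C)OB(OC1(C)C)[C@@]1(C)CCC(C)=C[C@H]1c1c(OC)cccc1OC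
A2 | alternative 1 | 4,4,5,5-tetramethyl-2-(4-methylcyclohexa-1,3-dien-1-yl)-1,3,2-dioxaborolane | CC1=CC=C(CC1)B1OC(C)(C)C(C)(C)O1
A3 | alternative 1 | 2,6-dimethoxyphenyl trifluoromethanesulfonate | COc1cccc(OC)c1OS(=O)(=O)C(F)(F)F
A4 | alternative 2 | tert-butyl{[(1S,2R)-2-(2,6-dimethoxyphenyl)-1,4-dimethylcyclohex-3-en-1-yl]methoxy}dimethylsilane | CC(C)(C)[Si](C)(C)OC[C@@]1(C)CCC(C)=C[C@H]1c1c(OC)cccc1OC
A5 | alternative 2 | tert-butyl{[(2S)-2-[(1R)-1-(2,6-dimethoxyphenyl)prop-2-en-1-yl]-2,5-dimethylhex-5-en-1-yl]oxy}dimethylsilane | CC(C)(C)[Si](C)(C)OC[C@@](C)(CCC(C)=C)[C@@H](C=C)c1c(OC)cccc1OC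
A6 | alternative 3 | (1S,2R)-2-(2,6-dimethoxyphenyl)-1,4-dimethylcyclohex-3-ene-1-carbonitrile | N#C[C@@]1(C)CCC(C)=C[C@H]1c1c(OC)cccc1OC
A7 | alternative 3 | (2R,5Z)-2-[(2,6-dimethoxyphenyl)(hydroxy)methyl]-2,5-dimethyl-6-(trimethylsilyl)hex-5-enenitrile (either configuration at the carbinol carbon) | N#C[C@@](C)(CC/C(C)=C\[Si](C)(C)C)C(O)c1c(OC)cccc1OC
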